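## Remarks on the chemistry

- Atom mapping check: in the iodophenol the C–I carbon becomes C4a, the C–OH carbon becomes C8a, and the two MOM ethers land on C5 and C7. In the alkyne the ethynyl carbon is ortho to one OMe, para to the other and meta to the OMOM group, which is the 2',4'-dimethoxy-5'-oxygenated ring B. The structures are consistent with the target and need no correction.
- Assumption: 5-bromo-2,4-dimethoxybenzaldehyde is taken as a catalogue compound, so ring B starts with its halogen already at the future C1' and one step is saved.
- Precursor design: the three phenols that must end free are carried as MOM ethers. These are inert to amine at 120 °C and to amide bases, and they are cleaved together at the end without touching the aryl methyl ethers. The phenol next to iodine stays free so that ring closure follows the carbonylation in the same flask.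

## Structural features

Artoindonesianin R is a 3-prenylated flavone: a benzene ring (ring A) fused through the C4a–C8a bond to a γ-pyranone (ring C), which carries a second benzene ring (ring B) on C2 through the C2–C1' bond and a 3-methylbut-2-enyl chain on C3. Ring A has the phloroglucinol pattern, with free hydroxyls at C5 (hydrogen-bonded to the C4 carbonyl) and C7. Ring B carries methoxy groups at C2' and C4' and a free hydroxyl at C5', so three ring B oxygens have to be told apart, and the 2'-O/5'-O pair is a hydroquinone monoether. There is no stereocenter and no alkene geometry (the prenyl terminus bears two methyl groups), and the crowded C2–C1' axis is not configurationally stable, so nothing stereochemical has to be set. The fragile groups are the trisubstituted prenyl alkene (acid-promoted Markovnikov addition, and no hydrogenation is allowed), the electron-rich phenols of rings A and B (oxidation), and C2 of the pyranone (ring opening by hydroxide or hard nucleophiles). The difficulty is regiochemical: one carbon substituent must go to C3 without C- or O-prenylation of the nucleophilic ring A, exactly one ring B oxygen must end free, and the C2=C3 bond is tetrasubstituted and flanked by an ortho-methoxyaryl group. The key step uses the fact that C4 is a single carbon bonded to C4a and C3 while O1 links C8a to C2. Ring C is therefore the sum of an ortho-iodophenol (C4a–I, C8a–OH), one molecule of carbon monoxide (C4) and an arylalkyne (C3≡C2–C1').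

## Logic of the disconnections

**19 ⇒ 18.** The three aryl O–CH2 acetal bonds are cut, so all three free phenols of 19 are masked by one kind of group. This turns an oxidisable triphenol into a compound that tolerates strong base and palladium chemistry. The forward step must be an acetal cleavage mild enough to leave the prenyl alkene and the aryl methyl ethers alone.

**18 ⇒ 14 + 15.** The C3–CH2 bond is cut. C3–H is the only vinylic C–H of 14 that is acidified by the adjacent carbonyl, and removing the prenyl group leaves a C3-unsubstituted flavone that a terminal alkyne can deliver. The gain is that the acid- and metal-sensitive alkene is absent from every earlier step. The demand is metalation at C3 in preference to the ring positions between oxygen substituents, and allylic substitution at the primary carbon of 15.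

**14 ⇒ 3 + 10 + 11.** The bonds C4a–C4, C3–C4 and O1–C2 are cut, which removes ring C in one stroke and leaves two benzene derivatives of similar size and a one-carbon unit. The forward step must insert 11 before the alkyne couples, and must close the six-membered pyranone in preference to the five-membered aurone.

**3 ⇒ 2 ⇒ 1.** The C–I bond is cut, then two O–CH2 bonds. 1 is threefold symmetric, so the only selectivities required are the degree of etherification and iodination ortho (not para) to the one free hydroxyl of 2.

**10 ⇒ 9 ⇒ 7 + 8.** The C–Si bond is cut, then the aryl–alkynyl bond. The two-carbon unit comes from 8, and the aryl partner is a bromide whose halogen is already at the correct position. The forward coupling must cope with an electron-rich, ortho-substituted aryl bromide.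

**7 ⇒ 6 ⇒ 4 (through 5).** The O–CH2 bond of the ring B acetal is cut, then the phenolic C–O bond is traced back to a formyl group by an oxidative aryl migration. This uses a benzaldehyde in which the bromine and both methoxy groups are already in place, so no ring B regiochemistry has to be created. The forward oxidation needs the aryl group, not hydrogen, to migrate.

## Other disconnections considered

**Alternative 1:** The cut goes through C4a–C4 and O1–C2. Ring A is then 1 itself, and C2, C3 with its prenyl group, C4 and ring B all sit in ethyl 2-[2,4-dimethoxy-5-(pivaloyloxy)benzoyl]-5-methylhex-4-enoate A1. Forward, 1 and A1 would be fused without catalyst at about 240–250 °C (Mentzer pyrone synthesis). A ring carbon of 1 is acylated by the ester carbon, the neighbouring hydroxyl condenses with the ketone, and ethanol and water are lost to give artoindonesianin R 5'-O-pivalate A2. Pivalate removal would finish.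
- In favour: ring A needs no protection, the symmetry of 1 removes any ring A regiochemistry, and the prenyl group is in place before ring closure, so no C3 metalation is needed. A1 should be reachable in about five steps from a ring B benzoic acid, for a total near seven steps. On step count and protecting-group economy this plan is the better one.
- Against: the temperature is severe for a substrate with a trisubstituted alkene. The enol oxygen of the α-prenyl ketoester can add to that alkene to give a dihydropyran. The opposite condensation sense (ring carbon onto the ketone, hydroxyl onto the ester) would give a 4-arylcoumarin. The pivalate can migrate to the ring A phenols.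
- Comparison: the chosen plan fixes the position of the carbonyl by construction, since carbon monoxide is inserted between two defined atoms, whereas here chromone versus coumarin rests on a thermal preference with a hindered α-substituted ketoester. The chosen plan is mechanistically safer; the alternative is shorter.

**Alternative 2:** The cut is inside ring B. The C1'–C2' bond is formed in the key step, and C5'–C6' earlier, when an alkynyllithium that already carries the complete prenylated chromone adds to a squaric acid monoester. Forward, heating 2-[(1-hydroxy-2-methoxy-4-oxocyclobut-2-en-1-yl)ethynyl]-5,7-bis(methoxymethoxy)-3-prenylchromen-4-one A3 in toluene would open the four-membered ring to an enynyl ketene, whose ketene carbon bonds to the distal alkyne carbon (Moore rearrangement). This would give 2-methoxy-5-[5,7-bis(methoxymethoxy)-4-oxo-3-prenylchromen-2-yl]-1,4-benzoquinone A4.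
- In favour: the 1,2,4-trioxygenation of ring B relative to C1' arises with complete regiocontrol, which equals the chosen plan on that point. The key step needs no reagent, no metal and no gas under pressure, which is operationally better.
- Against: it builds the one ring that can simply be bought. Rings A and C and the C3 prenylation remain to be solved in the alkyne precursor, whose acetylide would have to add to a ketone in the presence of its own electrophilic pyranone. A4 must then be reduced to 2-(2,5-dihydroxy-4-methoxyphenyl)-5,7-bis(methoxymethoxy)-3-prenylchromen-4-one A5 and methylated at the more hindered 2'-OH while the 5'-OH stays free. That runs against the natural reactivity order and forces a protect–methylate–deprotect detour. A4 is also an oxidant and enophile sitting next to the prenyl alkene.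
- Comparison: step economy is clearly worse (well above twelve steps), and the strategic bond set does not address ring C at all.

**Alternative 3:** The cut goes through C8a–O1, C4a–C4 and O1–C2. Forward, CsF would release 3,5-bis(methoxymethoxy)benzyne A7 from 3,5-bis(methoxymethoxy)-2-(trimethylsilyl)phenyl trifluoromethanesulfonate A6. The carboxylate of (E)-2-{[2,4-dimethoxy-5-(methoxymethoxy)phenyl]methylidene}-5-methylhex-4-enoic acid A8 would add through oxygen at C8a, the aryl anion at C4a would attack the acyl carbon, and the resulting ortho-hydroxyaryl enone would close by oxa-Michael addition. The product would be racemic trans-5,7-bis(methoxymethoxy)-2-[2,4-dimethoxy-5-(methoxymethoxy)phenyl]-3-prenylchroman-4-one A9.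
- In favour: three bonds form in one operation, as in the chosen plan (equal). The prenyl group arrives with the acid, so C3 metalation is avoided (better). No transition metal or carbon monoxide is needed (operationally better). The inductive effect of the oxygen next to the aryne places the nucleophilic oxygen at C8a, as required.
- Against: A9 is at the flavanone oxidation level. Two stereocenters are made only to be destroyed, and dehydrogenating a 3-alkylflavanone to a tetrasubstituted enone is an extra and not trivial step. A7 can undergo an ene reaction with the prenyl alkene, or be protonated after O-arylation before the acyl shift. A6 needs about four steps from 2 and begins with the same ortho-halogenation that leads to 3. A8 needs several steps of its own.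
- Comparison: about three steps longer than the chosen plan, and with less close analogy for this substitution pattern.

Key step: step 7

## Route

Step 1
Reactants: 1 phloroglucinol (benzene-1,3,5-triol)
Product: 2 3,5-bis(methoxymethoxy)phenol
Conditions: MOMCl (2.0 equiv, slow addition), i-Pr2NEt, DMF/CH2Cl2, 0 °C to rt
Reagents that add atoms: chloromethyl methyl ether (MOMCl), COCCl
Why: O-alkylation of the phenol by the α-chloro ether under amine base (acetal formation); the three hydroxyls are equivalent, so only the degree of alkylation has to be controlled, and the bis-ether is separated from mono- and tris-ether, which can be recycled.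

Step 2
Reactants: 2 3,5-bis(methoxymethoxy)phenol
Product: 3 2-iodo-3,5-bis(methoxymethoxy)phenol
Conditions: NIS (1.0 equiv), CH2Cl2, −20 to 0 °C, dark
Reagents that add atoms: N-iodosuccinimide, O=C1CCC(=O)N1I
Why: Electrophilic aromatic iodination of a phloroglucinol-type ring needs no acid, so the MOM ethers are safe; C2 (= C6) should be preferred over C4 because it is statistically doubled, less hindered than the position between two MOM ethers, and reached by hydrogen-bond-assisted delivery from the free hydroxyl in a non-polar solvent.

Step 3
Reactants: 4 5-bromo-2,4-dimethoxybenzaldehyde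
Product: 6 5-bromo-2,4-dimethoxyphenol, via 5-bromo-2,4-dimethoxyphenyl formate 5 (not isolated)
Conditions: mCPBA, CH2Cl2, 0 °C to rt; then K2CO3, MeOH, rt
Reagents that add atoms: 3-chloroperoxybenzoic acid (mCPBA), O=C(OO)c1cccc(Cl)c1
Why: Baeyer–Villiger (Dakin-type) oxidation; in the Criegee adduct the aryl group, made electron-rich by its ortho- and para-methoxy groups, migrates in preference to hydrogen, and the formate is methanolysed in the same flask.

Step 4
Reactants: 6 5-bromo-2,4-dimethoxyphenol
Product: 7 1-bromo-2,4-dimethoxy-5-(methoxymethoxy)benzene
Conditions: MOMCl, i-Pr2NEt, CH2Cl2, 0 °C to rt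
Reagents that add atoms: chloromethyl methyl ether (MOMCl), COCCl
Why: Standard O-alkylation of a single unhindered phenol to its MOM ether; the same protecting group as on ring A allows one global deprotection at the end.

Step 5
Reactants: 7 1-bromo-2,4-dimethoxy-5-(methoxymethoxy)benzene; 8 trimethylsilylacetylene
Product: 9 {[2,4-dimethoxy-5-(methoxymethoxy)phenyl]ethynyl}trimethylsilane
Conditions: PdCl2(PhCN)2 (3 mol%), [HP(t-Bu)3]BF4 (6 mol%), CuI (2 mol%), i-Pr2NH, dioxane, rt to 45 °C
Reagents that add atoms: none
Why: Sonogashira coupling; the bulky, electron-rich trialkylphosphine lets zerovalent palladium add oxidatively to the deactivated ortho/para-dimethoxy aryl bromide near room temperature, and the silyl group prevents double coupling.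

Step 6
Reactants: 9 {[2,4-dimethoxy-5-(methoxymethoxy)phenyl]ethynyl}trimethylsilane
Product: 10 1-ethynyl-2,4-dimethoxy-5-(methoxymethoxy)benzene
Conditions: K2CO3, MeOH, rt
Reagents that add atoms: none
Why: Methoxide-induced protodesilylation of an alkynylsilane; the MOM and methyl ethers are inert to base.

Step 7
Reactants: 3 2-iodo-3,5-bis(methoxymethoxy)phenol; 10 1-ethynyl-2,4-dimethoxy-5-(methoxymethoxy)benzene; 11 carbon monoxide
Product: 14 5,7-bis(methoxymethoxy)-2-[2,4-dimethoxy-5-(methoxymethoxy)phenyl]-4H-chromen-4-one, via ortho-hydroxyaryl ynone 12 (not isolated), via diethylamino enaminone 13 (not isolated)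
Conditions: PdCl2(PPh3)2 (5 mol%), CO (20 atm), Et2NH, 120 °C, autoclave
Reagents that add atoms: none
Why: The divalent precatalyst is reduced in situ to zerovalent palladium, which adds oxidatively to the C–I bond of 3; CO insertion gives an aroylpalladium iodide, amine-assisted exchange with the terminal alkyne 10 gives an aroyl(alkynyl)palladium species, and reductive elimination forms the C4a–C4 and C3–C4 bonds of ynone 12. Diethylamine then adds to the ynone in conjugate fashion to give enaminone 13, and the ortho phenol oxygen attacks C2 and expels the amine, forming O1–C2. The closest known reaction type is the palladium-catalysed carbonylative annulation of ortho-iodophenols with terminal alkynes in a secondary amine (carbonylative Sonogashira coupling followed by cyclisation). Ring C closes by a 6-endo-trig addition–elimination on the enaminone, which replaces the direct 6-endo-dig versus 5-exo-dig competition on the ynone. No stereocenter is formed. Three selectivities are needed: CO insertion before alkyne coupling (otherwise a 2-arylbenzofuran would result), which CO pressure, the absence of a copper cocatalyst and the fast migratory insertion of an electron-rich aryl group should secure; capture of the aroylpalladium by the alkyne and not by the amine solvent, which the two ortho oxygen substituents should favour by shielding the acyl carbon; and pyranone over aurone, which the enaminone pathway secures because the amine-bearing C2 is the only electrophilic carbon left. The MOM ethers, the aryl methyl ethers and the C3–H bond are inert to these basic conditions.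

Step 8
Reactants: 14 5,7-bis(methoxymethoxy)-2-[2,4-dimethoxy-5-(methoxymethoxy)phenyl]-4H-chromen-4-one; 15 prenyl bromide (1-bromo-3-methylbut-2-ene)
Product: 18 5,7-bis(methoxymethoxy)-2-[2,4-dimethoxy-5-(methoxymethoxy)phenyl]-3-(3-methylbut-2-en-1-yl)-4H-chromen-4-one, via 3-lithioflavone 16 (not isolated), via 3-cuprioflavone 17 (not isolated)
Conditions: LiN(i-Pr)2 (1.2 equiv), THF, −78 °C; CuBr·SMe2 (1.0 equiv), −78 °C; then 15, −78 to −20 °C
Reagents that add atoms: none
Why: Kinetic deprotonation of the flavone C3–H by a lithium amide at −78 °C is a known metalation (the ring C–H bonds between oxygen substituents need alkyllithium bases), and lithium-to-copper transmetalation gives a softer vinylcopper that should undergo allylic substitution at the primary carbon of 15, attack at the tertiary end being disfavoured because it would create a quaternary carbon; the low temperature suppresses ring opening of the metalated pyranone.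

Step 9
Reactants: 18 5,7-bis(methoxymethoxy)-2-[2,4-dimethoxy-5-(methoxymethoxy)phenyl]-3-(3-methylbut-2-en-1-yl)-4H-chromen-4-one
Product: 19 artoindonesianin R, 5,7-dihydroxy-2-(5-hydroxy-2,4-dimethoxyphenyl)-3-(3-methylbut-2-en-1-yl)-4H-chromen-4-one
Conditions: HCl (3 M aq), MeOH, rt to 45 °C
Reagents that add atoms: none
Why: Acid-catalysed acetal exchange transfers each methoxymethyl group to methanol while aryl methyl ethers are untouched; no free hydroxyl lies within reach of the prenyl alkene (2'-O is methylated, 5-OH is tied to the carbonyl), so cyclisation to a chroman is not available and mild temperature should hold back solvent addition to the alkene.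

## Compound list

1 | phloroglucinol (benzene-1,3,5-triol) | Oc1cc(O)cc(O)c1 | starting material
2 | 3,5-bis(methoxymethoxy)phenol | COCOc1cc(O)cc(OCOC)c1 | intermediate
3 | 2-iodo-3,5-bis(methoxymethoxy)phenol | COCOc1cc(O)c(I)c(OCOC)c1 | intermediate
4 | 5-bromo-2,4-dimethoxybenzaldehyde | COc1cc(OC)c(C=O)cc1Br | starting material
5 | 5-bromo-2,4-dimethoxyphenyl formate (formed in situ in step 3) | COc1cc(OC)c(OC=O)cc1Br | intermediate
6 | 5-bromo-2,4-dimethoxyphenol | COc1cc(OC)c(O)cc1Br | intermediate
7 | 1-bromo-2,4-dimethoxy-5-(methoxymethoxy)benzene | COCOc1cc(Br)c(OC)cc1OC | intermediate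
8 | trimethylsilylacetylene (ethynyltrimethylsilane) | C#C[Si](C)(C)C | starting material
9 | {[2,4-dimethoxy-5-(methoxymethoxy)phenyl]ethynyl}trimethylsilane | COCOc1cc(C#C[Si](C)(C)C)c(OC)cc1OC | intermediate
10 | 1-ethynyl-2,4-dimethoxy-5-(methoxymethoxy)benzene | C#Cc1cc(OCOC)c(OC)cc1OC | intermediate
11 | carbon monoxide | [C-]#[O+] | starting material
12 | 1-[2-hydroxy-4,6-bis(methoxymethoxy)phenyl]-3-[2,4-dimethoxy-5-(methoxymethoxy)phenyl]prop-2-yn-1-one (formed in situ in step 7) | COCOc1cc(O)c(C(=O)C#Cc2cc(OCOC)c(OC)cc2OC)c(OCOC)c1 | intermediate
13 | (E)-3-(diethylamino)-1-[2-hydroxy-4,6-bis(methoxymethoxy)phenyl]-3-[2,4-dimethoxy-5-(methoxymethoxy)phenyl]prop-2-en-1-one (formed in situ in step 7; E expected, geometry without consequence for ring closure) | COCOc1cc(O)c(C(=O)/C=C(/N(CC)CC)c2cc(OCOC)c(OC)cc2OC)c(OCOC)c1 | intermediate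
14 | 5,7-bis(methoxymethoxy)-2-[2,4-dimethoxy-5-(methoxymethoxy)phenyl]-4H-chromen-4-one | COCOc1cc(OCOC)c2c(c1)oc(-c1cc(OCOC)c(OC)cc1OC)cc2=O | intermediate
15 | prenyl bromide (1-bromo-3-methylbut-2-ene) | CC(C)=CCBr | starting material
16 | 3-lithio derivative of 14 (formed in situ in step 8) | [Li]c1c(-c2cc(OCOC)c(OC)cc2OC)oc2cc(OCOC)cc(OCOC)c2c1=O | intermediate
17 | 3-cuprio derivative of 14 (formed in situ in step 8) | [Cu]c1c(-c2cc(OCOC)c(OC)cc2OC)oc2cc(OCOC)cc(OCOC)c2c1=O | intermediate
18 | 5,7-bis(methoxymethoxy)-2-[2,4-dimethoxy-5-(methoxymethoxy)phenyl]-3-(3-methylbut-2-en-1-yl)-4H-chromen-4-one | COCOc1cc(OCOC)c2c(c1)oc(-c1cc(OCOC)c(OC)cc1OC)c(CC=C(C)C)c2=O | intermediate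
19 | artoindonesianin R, 5,7-dihydroxy-2-(5-hydroxy-2,4-dimethoxyphenyl)-3-(3-methylbut-2-en-1-yl)-4H-chromen-4-one | COc1cc(OC)c(-c2oc3cc(O)cc(O)c3c(=O)c2CC=C(C)C)cc1O | target

## Step count and risk

Total step count: 9. Longest linear sequence: 7 steps (steps 3, 4, 5, 6, 7, 8 and 9, from 4 to 19). The ring A branch (steps 1 and 2) joins at step 7.

**Step 7 (key step).** The likeliest failure is diversion of the aroylpalladium intermediate: capture by diethylamine to give an amide, or coupling of the alkyne before CO insertion. The cause is that the iodide sits between two oxygen substituents on a very electron-rich ring, which slows every step at the metal. The fallback uses no palladium and no carbon monoxide and sets out from 3 and 10. Compound 10 is deprotonated (n-BuLi, THF, −78 °C) and acylated with N-methoxy-N-methylcarbamoyl chloride to give N-methoxy-N-methyl-3-[2,4-dimethoxy-5-(methoxymethoxy)phenyl]prop-2-ynamide F1. Compound 3 is treated with n-BuLi (2.1 equiv, THF, −78 °C; deprotonation of the hydroxyl, then iodine–lithium exchange) and the aryllithium is added to F1. The chelated tetrahedral adduct collapses on work-up to 12. Stirring 12 in Et2NH/EtOH at rt closes the ring through 13, and the route is rejoined at 14.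

**Step 8.** The likeliest failures are loss of regiocontrol in the allylic substitution (attack at the tertiary carbon of 15, giving the 1,1-dimethylallyl isomer) and ring opening of the metalated pyranone by β-elimination of the phenoxide if the temperature rises before alkylation. The fallback sets out from 14. The same metalation and transmetalation are used, but with allyl bromide, for which both ends of the allyl unit are identical. This gives 5,7-bis(methoxymethoxy)-2-[2,4-dimethoxy-5-(methoxymethoxy)phenyl]-3-(prop-2-en-1-yl)-4H-chromen-4-one F2. Olefin cross-metathesis of F2 with excess 2-methyl-2-butene (second-generation Grubbs catalyst, CH2Cl2, 40 °C) converts the allyl group into the prenyl group and returns to the route at 18.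

**Step 2.** The likeliest failure is iodination para to the free hydroxyl (between the two MOM ethers) or double iodination, because all three open ring positions are strongly activated. The fallback sets out from 2 and replaces electrophilic control by directed metalation. Carbamoylation (ClCONEt2, K2CO3, MeCN, reflux) gives 3,5-bis(methoxymethoxy)phenyl N,N-diethylcarbamate F3. Ortho-lithiation at the position flanked by the carbamate and one MOM ether (s-BuLi, TMEDA, THF, −78 °C) and an I2 quench give 2-iodo-3,5-bis(methoxymethoxy)phenyl N,N-diethylcarbamate F4. Hydrolysis of the carbamate (KOH, EtOH, reflux) returns to the route at 3.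

**Step 9.** The likeliest failure is acid-promoted Markovnikov addition of methanol or HCl to the trisubstituted alkene while the slower 7- and 5'-MOM ethers are being cleaved. The fallback sets out from 14 and postpones the sensitive alkene until after the acid step. Compound 14 is allylated as described for step 8 to the 3-allyl flavone F2, whose monosubstituted alkene is far less prone to protonation. HCl/MeOH then gives 5,7-dihydroxy-2-(5-hydroxy-2,4-dimethoxyphenyl)-3-(prop-2-en-1-yl)-4H-chromen-4-one F5. Cross-metathesis of the free triphenol F5 with 2-methyl-2-butene (second-generation Grubbs catalyst, CH2Cl2, 40 °C) arrives directly at 19.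

**Step 5.** The likeliest failure is slow oxidative addition into the deactivated, ortho-substituted aryl bromide, so that oxidative dimerisation of 8 overtakes the cross-coupling. The fallback sets out from 7 and builds the alkyne from a carbonyl group. Bromine–lithium exchange (n-BuLi, THF, −78 °C) and formylation with DMF give 2,4-dimethoxy-5-(methoxymethoxy)benzaldehyde F6. Seyferth–Gilbert homologation with the Ohira–Bestmann reagent (dimethyl (1-diazo-2-oxopropyl)phosphonate, K2CO3, MeOH, rt) then returns to the route at 10, in the same number of steps as steps 5 and 6.

## Further compounds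

F1 | step 7 | N-methoxy-N-methyl-3-[2,4-dimethoxy-5-(methoxymethoxy)phenyl]prop-2-ynamide | COCOc1cc(C#CC(=O)N(C)OC)c(OC)cc1OC
F2 | step 8 | 5,7-bis(methoxymethoxy)-2-[2,4-dimethoxy-5-(methoxymethoxy)phenyl]-3-(prop-2-en-1-yl)-4H-chromen-4-one | COCOc1cc(OCOC)c2c(c1)oc(-c1cc(OCOC)c(OC)cc1OC)c(CC=C)c2=O
F3 | step 2 | 3,5-bis(methoxymethoxy)phenyl N,N-diethylcarbamate | CCN(CC)C(=O)Oc1cc(OCOC)cc(OCOC)c1
F4 | step 2 | 2-iodo-3,5-bis(methoxymethoxy)phenyl N,N-diethylcarbamate | CCN(CC)C(=O)Oc1cc(OCOC)cc(OCOC)c1I
F5 | step 9 | 5,7-dihydroxy-2-(5-hydroxy-2,4-dimethoxyphenyl)-3-(prop-2-en-1-yl)-4H-chromen-4-one | COc1cc(OC)c(-c2oc3cc(O)cc(O)c3c(=O)c2CC=C)cc1O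
F6 | step 5 | 2,4-dimethoxy-5-(methoxymethoxy)benzaldehyde | COCOc1cc(C=O)c(OC)cc1OC
A1 | alternative 1 | ethyl 2-[2,4-dimethoxy-5-(pivaloyloxy)benzoyl]-5-methylhex-4-enoate (racemic) | CCOC(=O)C(CC=C(C)C)C(=O)c1cc(OC(=O)C(C)(C)C)c(OC)cc1OC
A2 | alternative 1 | artoindonesianin R 5'-O-pivalate | CC(C)(C)C(=O)Oc1cc(-c2oc3cc(O)cc(O)c3c(=O)c2CC=C(C)C)c(OC)cc1OC
A3 | alternative 2 | 2-[(1-hydroxy-2-methoxy-4-oxocyclobut-2-en-1-yl)ethynyl]-5,7-bis(methoxymethoxy)-3-prenylchromen-4-one (racemic) | COC1=CC(=O)C1(O)C#Cc1oc2cc(OCOC)cc(OCOC)c2c(=O)c1CC=C(C)C
A4 | alternative 2 | 2-methoxy-5-[5,7-bis(methoxymethoxy)-4-oxo-3-prenylchromen-2-yl]-1,4-benzoquinone | COC1=CC(=O)C(=CC1=O)c1oc2cc(OCOC)cc(OCOC)c2c(=O)c1CC=C(C)C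
A5 | alternative 2 | 2-(2,5-dihydroxy-4-methoxyphenyl)-5,7-bis(methoxymethoxy)-3-prenylchromen-4-one | COc1cc(O)c(-c2oc3cc(OCOC)cc(OCOC)c3c(=O)c2CC=C(C)C)cc1O
A6 | alternative 3 | 3,5-bis(methoxymethoxy)-2-(trimethylsilyl)phenyl trifluoromethanesulfonate | COCOc1cc(OCOC)c([Si](C)(C)C)c(OS(=O)(=O)C(F)(F)F)c1
A7 | alternative 3 | 3,5-bis(methoxymethoxy)benzyne | COCOC1=CC(OCOC)=CC#C1
A8 | alternative 3 | (E)-2-{[2,4-dimethoxy-5-(methoxymethoxy)phenyl]methylidene}-5-methylhex-4-enoic acid | O=C(O)/C(CC=C(C)C)=C/c1cc(OCOC)c(OC)cc1OC
A9 | alternative 3 | racemic trans-5,7-bis(methoxymethoxy)-2-[2,4-dimethoxy-5-(methoxymethoxy)phenyl]-3-prenylchroman-4-one (relative configuration shown) | O=C1[C@@H](CC=C(C)C)[C@H](c2cc(OCOC)c(OC)cc2OC)Oc2cc(OCOC)cc(OCOC)c12
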